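**Retrosynthetic overview**

1. Target 14 ⇒ 13: the 2H‑pyran ring is opened at its aryl–CH= bond (C4a–C4). Compound 13 is the acyclic isomer, an aryl 1,1‑dimethylpropargyl ether, closed again by gold(I)‑catalysed 6‑endo‑dig hydroarylation.
2. Enabling feature: the hexasubstituted phloroglucinol ring of 13 has a single aromatic C–H (the future C4a). It lies ortho to the ether oxygen (the future O1), which already carries C2 with its two methyl groups and the C3≡C4 alkyne. The O1–C2 bond is never broken, so the ring oxygen cannot be exchanged for the neighbouring hydroxyl.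
3. 13 ⇒ ether 5 + pyranone 10 + one CH2 unit (Eschenmoser's salt): the methylene bridge is made by a Mannich / retro‑Michael / Friedel–Crafts‑type Michael coupling.
4. 5 ⇒ 3 by para‑selective O‑propargylation; 3 ⇒ phloroglucinol 1 + acid chloride 2. 10 ⇒ silyl enol ether 7 of pentan‑3‑one + malonyl dichloride 8.
5. Order of rings: benzene ring (purchased), 2‑pyranone ring (step 4), 2H‑pyran ring of the chromene (step 6).

Key step: step 6

Remark on the chemistry: the target has no stereocentre and its only non‑aromatic C=C lies in the six‑membered pyran ring (necessarily cis), so it is achiral and no enantiocontrol is needed.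

**Route**

Step 1
Reactants: 1 benzene‑1,3,5‑triol (phloroglucinol); 2 2‑methylpropanoyl chloride
Product: 3 2‑methyl‑1‑(2,4,6‑trihydroxyphenyl)propan‑1‑one
Conditions: AlCl3 (3.5 equiv), PhNO2–CH2Cl2, 0 °C → 50 °C; aq. HCl work‑up
Reagents that add atoms: none
Why: Friedel–Crafts acylation of the threefold‑activated ring should give C‑acylation, and the chelated, electron‑withdrawing ketone should then prevent a second acylation; no stereocentre is formed.

Step 2
Reactants: 3 2‑methyl‑1‑(2,4,6‑trihydroxyphenyl)propan‑1‑one; 4 3‑chloro‑3‑methylbut‑1‑yne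
Product: 5 1‑[2,6‑dihydroxy‑4‑(2‑methylbut‑3‑yn‑2‑yloxy)phenyl]‑2‑methylpropan‑1‑one
Conditions: K2CO3 (1.1 equiv), KI (cat.), CuI (cat.), acetone, 40 °C
Reagents that add atoms: none
Why: Williamson‑type O‑propargylation (copper/iodide‑assisted substitution at the tertiary propargylic chloride) should occur only at the para hydroxyl, because it is the most acidic one and the only one not engaged by hydrogen bonding to the ketone, so one equivalent of base ionises it alone.

Step 3
Reactants: 6 pentan‑3‑one
Product: 7 (Z)‑trimethyl(pent‑2‑en‑3‑yloxy)silane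
Conditions: TMSOTf, Et3N, CH2Cl2, 0 °C
Reagents that add atoms: trimethylsilyl trifluoromethanesulfonate, C[Si](C)(C)OS(=O)(=O)C(F)(F)F
Why: Soft enolisation and O‑silylation of a symmetrical ketone can give only one constitutional silyl enol ether, and its double‑bond geometry (Z expected, E equally usable) is lost in step 4.

Step 4
Reactants: 7 (Z)‑trimethyl(pent‑2‑en‑3‑yloxy)silane; 8 propanedioyl dichloride (malonyl dichloride)
Product: 10 6‑ethyl‑4‑hydroxy‑5‑methyl‑2H‑pyran‑2‑one, via 4‑methyl‑3,5‑dioxoheptanoyl chloride 9 (not isolated)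
Conditions: Et2O, −78 °C → rt; aqueous work‑up
Reagents that add atoms: none
Why: Effenberger‑type pyranone synthesis, in which one acyl chloride group C‑acylates the silyl enol ether, the enol of the resulting β‑diketone is O‑acylated by the second acyl chloride (lactonisation) and tautomerisation gives the 4‑hydroxy‑2‑pyranone; the transient stereocentre of 9 disappears.

Step 5
Reactants: 10 6‑ethyl‑4‑hydroxy‑5‑methyl‑2H‑pyran‑2‑one; 5 1‑[2,6‑dihydroxy‑4‑(2‑methylbut‑3‑yn‑2‑yloxy)phenyl]‑2‑methylpropan‑1‑one
Product: 13 3‑{[2,4‑dihydroxy‑3‑(2‑methylpropanoyl)‑6‑(2‑methylbut‑3‑yn‑2‑yloxy)phenyl]methyl}‑6‑ethyl‑4‑hydroxy‑5‑methyl‑2H‑pyran‑2‑one, via pyranone Mannich base 11 (not isolated), via 3‑methylidenepyran‑2,4‑dione 12 (not isolated)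
Conditions: 10, Eschenmoser's salt (1.0 equiv), MeCN, rt; then 5 (3 equiv, excess recovered), 60 °C
Reagents that add atoms: N,N‑dimethylmethyleneiminium iodide (Eschenmoser's salt), C=[N+](C)C.[I-]
Why: Mannich reaction at the nucleophilic C3 of the 4‑hydroxypyranone, thermal retro‑Michael loss of dimethylamine to the 3‑methylidene dione and Friedel–Crafts‑type conjugate addition of a ring carbon of 5 should give the bridge; the two free ring positions of 5 are equivalent, the excess of 5 should hold back a second alkylation, and the propargyl ether stays below its rearrangement temperature.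

Step 6
Reactants: 13 3‑{[2,4‑dihydroxy‑3‑(2‑methylpropanoyl)‑6‑(2‑methylbut‑3‑yn‑2‑yloxy)phenyl]methyl}‑6‑ethyl‑4‑hydroxy‑5‑methyl‑2H‑pyran‑2‑one
Product: 14 3‑{[5,7‑dihydroxy‑2,2‑dimethyl‑6‑(2‑methylpropanoyl)‑2H‑chromen‑8‑yl]methyl}‑6‑ethyl‑4‑hydroxy‑5‑methyl‑2H‑pyran‑2‑one
Conditions: Ph3PAuNTf2 (5 mol%), 1,2‑dichloroethane, rt → 40 °C
Reagents that add atoms: none
Why: Cationic gold(I) π‑activates the terminal alkyne of 13, the lone aromatic C–H carbon (ortho to the ether oxygen and to a hydroxyl, para to the other hydroxyl) attacks the terminal alkyne carbon anti to gold, and rearomatisation followed by protodeauration of the vinylgold species releases the 2H‑pyran ring and the catalyst. The closest known reaction type is the gold(I)‑ or platinum‑catalysed intramolecular hydroarylation (cycloisomerisation) of aryl 1,1‑dimethylpropargyl ethers to 2,2‑dimethyl‑2H‑chromenes. The ring is closed in the 6‑endo‑dig mode by forming the aryl–C4 bond, and no stereocentre is created because the new alkene is cis by being in the ring. The step needs the right oxygen in the ring, the right carbon, and endo rather than exo closure: the oxygen is fixed because the O–C(CH3)2 bond made in step 2 is never broken (a thermal propargyl Claisen/ortho‑quinone methide sequence would let the neighbouring free hydroxyl close instead), the carbon is fixed because the ring has only one unsubstituted position, and endo closure is favoured by the short O–C tether and the terminal alkyne, with the two methyl groups holding the alkyne over the ring. The free phenols, the chelated ketone and the pyranone enol should need no protection because the carbophilic catalyst activates only the alkyne under neutral conditions.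

**Compound list**

1 | benzene‑1,3,5‑triol (phloroglucinol) | Oc1cc(O)cc(O)c1 | starting material
2 | 2‑methylpropanoyl chloride (isobutyryl chloride) | CC(C)C(Cl)=O | starting material
3 | 2‑methyl‑1‑(2,4,6‑trihydroxyphenyl)propan‑1‑one | CC(C)C(=O)c1c(O)cc(O)cc1O | intermediate
4 | 3‑chloro‑3‑methylbut‑1‑yne | CC(C)(Cl)C#C | starting material
5 | 1‑[2,6‑dihydroxy‑4‑(2‑methylbut‑3‑yn‑2‑yloxy)phenyl]‑2‑methylpropan‑1‑one | CC(C)C(=O)c1c(O)cc(OC(C)(C)C#C)cc1O | intermediate
6 | pentan‑3‑one | CCC(=O)CC | starting material
7 | (Z)‑trimethyl(pent‑2‑en‑3‑yloxy)silane | CC/C(O[Si](C)(C)C)=C/C | intermediate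
8 | propanedioyl dichloride (malonyl dichloride) | ClC(=O)CC(Cl)=O | starting material
9 | 4‑methyl‑3,5‑dioxoheptanoyl chloride (racemic, enolisable; not isolated) | CCC(=O)C(C)C(=O)CC(Cl)=O | intermediate
10 | 6‑ethyl‑4‑hydroxy‑5‑methyl‑2H‑pyran‑2‑one | CCc1oc(=O)cc(O)c1C | intermediate
11 | 3‑[(dimethylamino)methyl]‑6‑ethyl‑4‑hydroxy‑5‑methyl‑2H‑pyran‑2‑one (formed as its hydroiodide; not isolated) | CCc1oc(=O)c(CN(C)C)c(O)c1C | intermediate
12 | 6‑ethyl‑5‑methyl‑3‑methylidene‑2H‑pyran‑2,4(3H)‑dione (not isolated) | CCC1=C(C)C(=O)C(=C)C(=O)O1 | intermediate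
13 | 3‑{[2,4‑dihydroxy‑3‑(2‑methylpropanoyl)‑6‑(2‑methylbut‑3‑yn‑2‑yloxy)phenyl]methyl}‑6‑ethyl‑4‑hydroxy‑5‑methyl‑2H‑pyran‑2‑one | CCc1oc(=O)c(Cc2c(O)c(C(=O)C(C)C)c(O)cc2OC(C)(C)C#C)c(O)c1C | intermediate
14 | 3‑{[5,7‑dihydroxy‑2,2‑dimethyl‑6‑(2‑methylpropanoyl)‑2H‑chromen‑8‑yl]methyl}‑6‑ethyl‑4‑hydroxy‑5‑methyl‑2H‑pyran‑2‑one | CCc1oc(=O)c(Cc2c(O)c(C(=O)C(C)C)c(O)c3c2OC(C)(C)C=C3)c(O)c1C | target

**Step count**

Total: 6 steps. Longest linear sequence: 4 steps (steps 1, 2, 5, 6; the pyranone branch, steps 3, 4, 5, 6, is equally long).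

**Steps most likely to fail, with fallbacks**

Step 6. The gold catalyst may be sequestered by the chelating hydroxy‑ketone and pyranone enol, the tertiary propargylic C–O bond may ionise with loss of the side chain, or closure may go exo. The fallback closes the ring thermally by a propargyl Claisen / [1,5]‑hydrogen shift / oxa‑6π cascade, after capping every hydroxyl so that only the oxygen that carried the propargyl group can close. It sets out from 13, which is peracetylated (Ac2O, pyridine, DMAP, rt) to the tri‑O‑acetate of 13 F1. Heating (o‑xylene, 140 °C) should convert it into the tri‑O‑acetate of 14 F2, since the [3,3] shift can only reach the one free ortho carbon and the phenol set free is then the only hydroxyl in the molecule. Methanolysis (K2CO3, MeOH, 0 °C → rt) of F2 comes back to the route at 14.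

Step 5. The ether 5 has two equivalent nucleophilic ring carbons and may be alkylated twice, and the pyranone may be consumed by self‑condensation through its methylidene dione. The fallback reverses the polarity of the coupling and sets out from 5. One equivalent of Eschenmoser's salt (CH2Cl2, 0 °C) should give the benzylic Mannich base 1‑[3‑[(dimethylamino)methyl]‑2,6‑dihydroxy‑4‑(2‑methylbut‑3‑yn‑2‑yloxy)phenyl]‑2‑methylpropan‑1‑one F3, whose ammonium salt is deactivated toward a second substitution. Heating F3 with pyranone 10 (1,4‑dioxane, 80 °C) should expel dimethylamine to give an ortho‑quinone methide on the phloroglucinol side, which is trapped at C3 of 10 by conjugate addition; this comes back to the route at 13.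

Step 4. O‑Acylation of the silyl enol ether, hydrolysis of the moisture‑sensitive acid chloride and oligomerisation may compete with the C‑acylation/lactonisation sequence. The fallback builds the open‑chain triketide first and sets out from 6. BF3‑mediated C‑acetylation with acetic anhydride (BF3·2AcOH, then aq. NaOAc) should give 3‑methylhexane‑2,4‑dione F4. Its dianion (NaH, then n‑BuLi, THF, 0 °C), formed at the central carbon and then at the terminal methyl group, is carboxylated with CO2 to 4‑methyl‑3,5‑dioxoheptanoic acid F5. Cyclodehydration (TFAA, TFA, rt) comes back to the route at 10.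

**Further compounds**

F1 | step 6 | tri‑O‑acetate of 13 (both phenolic hydroxyls and the pyranone 4‑hydroxyl acetylated) | CCc1oc(=O)c(Cc2c(OC(C)=O)c(C(=O)C(C)C)c(OC(C)=O)cc2OC(C)(C)C#C)c(OC(C)=O)c1C
F2 | step 6 | tri‑O‑acetate of 14 (both phenolic hydroxyls and the pyranone 4‑hydroxyl acetylated) | CCc1oc(=O)c(Cc2c(OC(C)=O)c(C(=O)C(C)C)c(OC(C)=O)c3c2OC(C)(C)C=C3)c(OC(C)=O)c1C
F3 | step 5 | 1‑[3‑[(dimethylamino)methyl]‑2,6‑dihydroxy‑4‑(2‑methylbut‑3‑yn‑2‑yloxy)phenyl]‑2‑methylpropan‑1‑one | CC(C)C(=O)c1c(O)cc(OC(C)(C)C#C)c(CN(C)C)c1O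
F4 | step 4 | 3‑methylhexane‑2,4‑dione (racemic, enolisable) | CCC(=O)C(C)C(C)=O
F5 | step 4 | 4‑methyl‑3,5‑dioxoheptanoic acid (racemic, enolisable) | CCC(=O)C(C)C(=O)CC(O)=O
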